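**Retrosynthetic overview**

1. The last step is acid methanolysis of the three MOM ethers of the fully assembled (2S)-flavanone; nothing else changes once ring C exists.
2. Ring C is closed by the O1–C8a bond: the C2 alkoxide attacks C8a of ring A and expels fluoride. The enabling feature is that C8a lies ortho to the C4 carbonyl, so O1–C8a=C4a–C4=O is a vinylogous ester built into ring A and C8a is an acceptor carbon; O1 and C4 are 1,3-related through C2–C3, exactly like the ring oxygen and acyl carbon of a β-lactone.
3. Ring C therefore comes from an ortho-fluoroaryllithium of ring A (an aryne-type C4a/C8a synthon) and an enantiopure 4-aryl-β-lactone: acylation makes C4a–C4 and releases the very alkoxide that then closes O1–C8a, all in one flask.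
4. Ring A block: 5-fluororesorcinol bis-MOM ether, three successive directed ortho-metalations (C6 prenyl, C8 prenyl, then the lithium used in the key step); fluorine directs first and leaves last.
5. Ring B block: Stille prenylation of a bromo-isovanillin-type aldehyde, catalytic asymmetric acetate aldol (sets C2), β-lactonisation. Rings A and B are bought as arenes, the β-lactone is a temporary ring, ring C is formed last.

Key step: step 9

Remark: 5-fluororesorcinol and 3-bromo-5-hydroxy-4-methoxybenzaldehyde are taken as catalogue compounds, and the target is read as the (2S)-flavanone.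

**Route**

Step 1
Reactants: 1 5-fluororesorcinol
Product: 2 1-fluoro-3,5-bis(methoxymethoxy)benzene
Conditions: MOMCl (2.4 equiv), i-Pr2NEt, CH2Cl2, 0 °C to rt
Reagents that add atoms: chloromethyl methyl ether, COCCl
Why: Base-mediated O-alkylation of both phenols (Williamson-type etherification) gives the bis-MOM ether, whose acetal oxygens later direct the ortho-metalations and which is removed by acid at the end.

Step 2
Reactants: 2 1-fluoro-3,5-bis(methoxymethoxy)benzene
Product: 4 5-fluoro-1,3-bis(methoxymethoxy)-2-(3-methylbut-2-en-1-yl)benzene, via aryllithium 3 (not isolated)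
Conditions: n-BuLi, Et2O, 0 °C; CuBr·SMe2 (10 mol%), prenyl bromide, −40 °C to rt
Reagents that add atoms: 1-bromo-3-methylbut-2-ene (prenyl bromide), CC(C)=CCBr
Why: Directed ortho-metalation at the carbon flanked by both MOM ethers (cooperative coordination control in ether) should give aryllithium 3, and copper-catalysed allylic substitution at the primary carbon of prenyl bromide installs the future C6 prenyl group.

Step 3
Reactants: 4 5-fluoro-1,3-bis(methoxymethoxy)-2-(3-methylbut-2-en-1-yl)benzene
Product: 6 1-fluoro-3,5-bis(methoxymethoxy)-2,4-bis(3-methylbut-2-en-1-yl)benzene, via aryllithium 5 (not isolated)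
Conditions: n-BuLi, THF, −78 °C; CuBr·SMe2 (20 mol%), prenyl bromide, −78 °C, then to 0 °C
Reagents that add atoms: 1-bromo-3-methylbut-2-ene (prenyl bromide), CC(C)=CCBr
Why: A second directed ortho-metalation, now at one of the two symmetry-equivalent positions flanked by fluorine and a MOM ether, is held at −78 °C so that the ortho-fluoroaryllithium 5 does not lose LiF, and copper-catalysed SN2 prenylation installs the future C8 prenyl group.

Step 4
Reactants: 7 3-bromo-5-hydroxy-4-methoxybenzaldehyde
Product: 8 3-bromo-4-methoxy-5-(methoxymethoxy)benzaldehyde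
Conditions: MOMCl (1.3 equiv), i-Pr2NEt, CH2Cl2, 0 °C to rt
Reagents that add atoms: chloromethyl methyl ether, COCCl
Why: Williamson-type O-alkylation masks the phenol as a MOM ether that survives the organometallic steps and is removed together with the ring-A MOM groups.

Step 5
Reactants: 8 3-bromo-4-methoxy-5-(methoxymethoxy)benzaldehyde
Product: 9 4-methoxy-3-(methoxymethoxy)-5-(3-methylbut-2-en-1-yl)benzaldehyde
Conditions: tributyl(prenyl)stannane, Pd(PPh3)4 (5 mol%), DMF, 90 °C
Reagents that add atoms: tributyl(3-methylbut-2-en-1-yl)stannane, CC(C)=CC[Sn](CCCC)(CCCC)CCCC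
Why: Stille coupling (oxidative addition of the aryl bromide to zerovalent palladium, transmetalation, reductive elimination) should deliver the linear prenyl arene and tolerates the free aldehyde.

Step 6
Reactants: 9 4-methoxy-3-(methoxymethoxy)-5-(3-methylbut-2-en-1-yl)benzaldehyde
Product: 11 methyl (3S)-3-hydroxy-3-[4-methoxy-3-(methoxymethoxy)-5-(3-methylbut-2-en-1-yl)phenyl]propanoate, via trichlorosilyl ether 10 (not isolated)
Conditions: CH2=C(OMe)OTBS, SiCl4, chiral 2,2′-diamino-1,1′-binaphthyl-derived bisphosphoramide (5 mol%, the antipode that directs Si-face addition), i-Pr2NEt (10 mol%), CH2Cl2, −78 °C; sat. aq. NaHCO3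
Reagents that add atoms: 1-(tert-butyldimethylsilyloxy)-1-methoxyethene, C=C(OC)O[Si](C)(C)C(C)(C)C
Why: Lewis-base-catalysed Mukaiyama aldol addition in which the chiral phosphoramide-bound trichlorosilyl cation activates the aldehyde and leaves its Si face open to the silyl ketene acetal, so that the carbinol centre (the future C2) is set as (S) under catalyst control, the silyl ether 10 being hydrolysed on work-up.

Step 7
Reactants: 11 methyl (3S)-3-hydroxy-3-[4-methoxy-3-(methoxymethoxy)-5-(3-methylbut-2-en-1-yl)phenyl]propanoate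
Product: 13 (3S)-3-hydroxy-3-[4-methoxy-3-(methoxymethoxy)-5-(3-methylbut-2-en-1-yl)phenyl]propanoic acid, via lithium carboxylate 12 (not isolated)
Conditions: LiOH, THF/H2O, 0 °C to rt; 1 M HCl to pH 4, 0 °C
Reagents that add atoms: lithium hydroxide, [Li+].[OH-]
Why: Saponification of the methyl ester (acyl substitution by hydroxide, then mild acidification) gives the β-hydroxy acid without touching the carbinol centre, which stays (S).

Step 8
Reactants: 13 (3S)-3-hydroxy-3-[4-methoxy-3-(methoxymethoxy)-5-(3-methylbut-2-en-1-yl)phenyl]propanoic acid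
Product: 14 (4S)-4-[4-methoxy-3-(methoxymethoxy)-5-(3-methylbut-2-en-1-yl)phenyl]oxetan-2-one
Conditions: PhSO2Cl (2 equiv), pyridine, 0 °C
Reagents that add atoms: none
Why: β-Lactonisation by carboxyl activation as the mixed carboxylic–sulfonic anhydride and attack of the β-hydroxyl on the acyl carbon; the carbinol C–O bond is not broken, so the centre stays (S).

Step 9
Reactants: 6 1-fluoro-3,5-bis(methoxymethoxy)-2,4-bis(3-methylbut-2-en-1-yl)benzene; 14 (4S)-4-[4-methoxy-3-(methoxymethoxy)-5-(3-methylbut-2-en-1-yl)phenyl]oxetan-2-one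
Product: 17 (2S)-2-[4-methoxy-3-(methoxymethoxy)-5-(3-methylbut-2-en-1-yl)phenyl]-5,7-bis(methoxymethoxy)-6,8-bis(3-methylbut-2-en-1-yl)-2,3-dihydro-4H-chromen-4-one, via aryllithium 15 (not isolated), via lithium aldolate 16 (not isolated)
Conditions: n-BuLi (1.0 equiv), THF, −78 °C; cannulate into 14 (1.1 equiv), THF, −78 °C; DMPU, −78 to 0 °C; pH 7 buffer
Reagents that add atoms: none
Why: Proposed new method: aryllithium 15, stable below −60 °C and acting as an aryne-type C4a/C8a synthon, should add to the strained carbonyl of lactone 14 with acyl–oxygen cleavage (closest known reactions: openings of β-lactones by hard lithium carbanions to β-hydroxy ketones, and the annulation of arynes with salicylates to xanthones), so that the group expelled is the C2 alkoxide itself and aldolate 16 arises with no added base. The ketone just formed then activates the ortho carbon C8a, and O1 attacks it in an intramolecular SNAr (addition–elimination through an anionic σ-adduct whose charge rests on the C4 carbonyl), closing ring C as a six-membered ring with irreversible loss of LiF, as in the known alkoxide and phenoxide closures of ortho-fluoroaryl ketones to chromanones and xanthones. No stereocentre is created: C2 comes from lactone 14, and since neither its C–O nor its C–H bond is broken the (S) configuration should be carried over unchanged. The step needs acyl- over alkyl-oxygen attack and addition over α-deprotonation (hard nucleophile, ring strain, −78 °C, inverse addition) and no second addition (the new ketone carries two ortho substituents). It also needs ring closure to outrun retro-aldol cleavage or elimination of 16, which is favoured because no excess base is present, the alkoxide is freed from lithium by DMPU only after acylation is complete, and no base remains to reopen ring C once 16 is consumed. The regiochemistry of the closure is fixed because C8a is the only carbon bearing a leaving group.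

Step 10
Reactants: 17 (2S)-2-[4-methoxy-3-(methoxymethoxy)-5-(3-methylbut-2-en-1-yl)phenyl]-5,7-bis(methoxymethoxy)-6,8-bis(3-methylbut-2-en-1-yl)-2,3-dihydro-4H-chromen-4-one
Product: 18 isoamoritin
Conditions: 3 M HCl in MeOH/THF, 40 °C
Reagents that add atoms: none
Why: Acid-catalysed methanolysis of the three MOM acetals (transacetalisation to dimethoxymethane) should free the 5-, 7- and 3′-hydroxyls under mild conditions of the kind used for MOM-protected prenylflavanones, leaving C2 and the prenyl groups untouched.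

**Compound list**

1 | 5-fluororesorcinol (5-fluorobenzene-1,3-diol) | Oc1cc(O)cc(F)c1 | starting material
2 | 1-fluoro-3,5-bis(methoxymethoxy)benzene | COCOc1cc(F)cc(OCOC)c1 | intermediate
3 | [4-fluoro-2,6-bis(methoxymethoxy)phenyl]lithium | [Li]c1c(OCOC)cc(F)cc1OCOC | intermediate
4 | 5-fluoro-1,3-bis(methoxymethoxy)-2-(3-methylbut-2-en-1-yl)benzene | COCOc1cc(F)cc(OCOC)c1CC=C(C)C | intermediate
5 | [2-fluoro-4,6-bis(methoxymethoxy)-5-(3-methylbut-2-en-1-yl)phenyl]lithium | [Li]c1c(F)cc(OCOC)c(CC=C(C)C)c1OCOC | intermediate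
6 | 1-fluoro-3,5-bis(methoxymethoxy)-2,4-bis(3-methylbut-2-en-1-yl)benzene | Fc1cc(OCOC)c(CC=C(C)C)c(OCOC)c1CC=C(C)C | intermediate
7 | 3-bromo-5-hydroxy-4-methoxybenzaldehyde | COc1c(O)cc(C=O)cc1Br | starting material
8 | 3-bromo-4-methoxy-5-(methoxymethoxy)benzaldehyde | COCOc1cc(C=O)cc(Br)c1OC | intermediate
9 | 4-methoxy-3-(methoxymethoxy)-5-(3-methylbut-2-en-1-yl)benzaldehyde | COCOc1cc(C=O)cc(CC=C(C)C)c1OC | intermediate
10 | methyl (3S)-3-[4-methoxy-3-(methoxymethoxy)-5-(3-methylbut-2-en-1-yl)phenyl]-3-(trichlorosilyloxy)propanoate | COC(=O)C[C@@H](c1cc(OCOC)c(OC)c(CC=C(C)C)c1)O[Si](Cl)(Cl)Cl | intermediate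
11 | methyl (3S)-3-hydroxy-3-[4-methoxy-3-(methoxymethoxy)-5-(3-methylbut-2-en-1-yl)phenyl]propanoate | COC(=O)C[C@@H](c1cc(OCOC)c(OC)c(CC=C(C)C)c1)O | intermediate
12 | lithium (3S)-3-hydroxy-3-[4-methoxy-3-(methoxymethoxy)-5-(3-methylbut-2-en-1-yl)phenyl]propanoate | [Li+].[O-]C(=O)C[C@@H](c1cc(OCOC)c(OC)c(CC=C(C)C)c1)O | intermediate
13 | (3S)-3-hydroxy-3-[4-methoxy-3-(methoxymethoxy)-5-(3-methylbut-2-en-1-yl)phenyl]propanoic acid | OC(=O)C[C@@H](c1cc(OCOC)c(OC)c(CC=C(C)C)c1)O | intermediate
14 | (4S)-4-[4-methoxy-3-(methoxymethoxy)-5-(3-methylbut-2-en-1-yl)phenyl]oxetan-2-one | O=C1C[C@@H](c2cc(OCOC)c(OC)c(CC=C(C)C)c2)O1 | intermediate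
15 | [2-fluoro-4,6-bis(methoxymethoxy)-3,5-bis(3-methylbut-2-en-1-yl)phenyl]lithium | [Li]c1c(F)c(CC=C(C)C)c(OCOC)c(CC=C(C)C)c1OCOC | intermediate
16 | lithium (1S)-3-[2-fluoro-4,6-bis(methoxymethoxy)-3,5-bis(3-methylbut-2-en-1-yl)phenyl]-1-[4-methoxy-3-(methoxymethoxy)-5-(3-methylbut-2-en-1-yl)phenyl]-3-oxopropan-1-olate | O=C(C[C@@H](c1cc(OCOC)c(OC)c(CC=C(C)C)c1)[O-])c1c(F)c(CC=C(C)C)c(OCOC)c(CC=C(C)C)c1OCOC.[Li+] | intermediate
17 | (2S)-2-[4-methoxy-3-(methoxymethoxy)-5-(3-methylbut-2-en-1-yl)phenyl]-5,7-bis(methoxymethoxy)-6,8-bis(3-methylbut-2-en-1-yl)-2,3-dihydro-4H-chromen-4-one | COc1c(OCOC)cc([C@@H]2CC(=O)c3c(OCOC)c(CC=C(C)C)c(OCOC)c(CC=C(C)C)c3O2)cc1CC=C(C)C | intermediate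
18 | isoamoritin, (2S)-5,7-dihydroxy-2-[3-hydroxy-4-methoxy-5-(3-methylbut-2-en-1-yl)phenyl]-6,8-bis(3-methylbut-2-en-1-yl)-2,3-dihydro-4H-chromen-4-one | COc1c(O)cc([C@@H]2CC(=O)c3c(O)c(CC=C(C)C)c(O)c(CC=C(C)C)c3O2)cc1CC=C(C)C | target

**Count and risks**

Total step count: 10. Longest linear sequence: 7 steps (steps 4 to 10, from 3-bromo-5-hydroxy-4-methoxybenzaldehyde).

Steps most likely to fail:

1. Step 9 (proposed new method). Retro-aldol cleavage or β-elimination of the lithium aldolate may compete with ring closure, and proton transfer from the lactone or the new ketone to the aryllithium may compete with acylation, so that yield and enantiopurity are lost. The fallback sets out from 6 and 14 and comes back at 17. Only the acylation is run (15 added to 14 at −78 °C, quenched cold with AcOH), and the β-hydroxy ketone F1 is isolated. It is reduced with NaBH4 (MeOH, 0 °C) to the 1,3-diol F2, in which the new C4 centre is irrelevant and retro-aldol cleavage is no longer possible. Ring C is then closed through the same O1–C8a bond by SNAr of the dialkoxide on the fluoroarene (KOtBu, DMSO, 60 °C), a known closure of ortho-fluoroaryl alkanols to chromans, giving the flavan-4-ol F3. Oxidation of the benzylic alcohol with DMP (CH2Cl2, NaHCO3) returns 17.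

2. Step 8. The electron-rich benzylic C–O bond of the activated acid or of the lactone may ionise, leading to decarboxylative fragmentation to a styrene, or the benzylic hydroxyl may be sulfonylated instead of the carboxyl group. The fallback sets out from 11 and comes back at 17 without any β-lactone. Ester 11 is converted into the N-methoxy-N-methylamide F4 (MeNHOMe·HCl, i-PrMgCl, THF, −20 °C) and silylated to the triethylsilyl ether F5 (TESCl, imidazole, DMF). Aryllithium 15 (from 6, n-BuLi, THF, −78 °C) is added in a Weinreb ketone synthesis to give the β-silyloxy ketone F6. Ring C is closed at O1–C8a by fluoride-triggered desilylation and SNAr (CsF, DMF, 0 °C) to give 17.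

3. Step 2. Metalation may occur next to fluorine instead of between the two MOM ethers, which would give the regioisomeric prenyl arene and, at 0 °C, loss of material through aryne formation. The fallback sets out from 2 and comes back at 4. Both fluorine-flanked positions are blocked by in situ trapping (LDA, TMSCl, THF, −78 °C) to give the bis(trimethylsilyl)arene F7. The only remaining ring position is metalated and prenylated (n-BuLi, THF, 0 °C; CuBr·SMe2 (10 mol%), prenyl bromide) to give the prenylated bis(silyl)arene F8. Protodesilylation (TBAF, wet THF, 60 °C) returns 4.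

**Further compounds**

F1 | step 9 | (3S)-1-[2-fluoro-4,6-bis(methoxymethoxy)-3,5-bis(3-methylbut-2-en-1-yl)phenyl]-3-hydroxy-3-[4-methoxy-3-(methoxymethoxy)-5-(3-methylbut-2-en-1-yl)phenyl]propan-1-one | O=C(C[C@@H](c1cc(OCOC)c(OC)c(CC=C(C)C)c1)O)c1c(F)c(CC=C(C)C)c(OCOC)c(CC=C(C)C)c1OCOC
F2 | step 9 | (1S,3RS)-3-[2-fluoro-4,6-bis(methoxymethoxy)-3,5-bis(3-methylbut-2-en-1-yl)phenyl]-1-[4-methoxy-3-(methoxymethoxy)-5-(3-methylbut-2-en-1-yl)phenyl]propane-1,3-diol | OC(C[C@@H](c1cc(OCOC)c(OC)c(CC=C(C)C)c1)O)c1c(F)c(CC=C(C)C)c(OCOC)c(CC=C(C)C)c1OCOC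
F3 | step 9 | (2S,4RS)-2-[4-methoxy-3-(methoxymethoxy)-5-(3-methylbut-2-en-1-yl)phenyl]-5,7-bis(methoxymethoxy)-6,8-bis(3-methylbut-2-en-1-yl)-3,4-dihydro-2H-chromen-4-ol | COc1c(OCOC)cc([C@@H]2CC(O)c3c(OCOC)c(CC=C(C)C)c(OCOC)c(CC=C(C)C)c3O2)cc1CC=C(C)C
F4 | step 8 | (3S)-3-hydroxy-N-methoxy-3-[4-methoxy-3-(methoxymethoxy)-5-(3-methylbut-2-en-1-yl)phenyl]-N-methylpropanamide | CON(C)C(=O)C[C@@H](c1cc(OCOC)c(OC)c(CC=C(C)C)c1)O
F5 | step 8 | (3S)-N-methoxy-3-[4-methoxy-3-(methoxymethoxy)-5-(3-methylbut-2-en-1-yl)phenyl]-N-methyl-3-(triethylsilyloxy)propanamide | CON(C)C(=O)C[C@@H](c1cc(OCOC)c(OC)c(CC=C(C)C)c1)O[Si](CC)(CC)CC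
F6 | step 8 | (3S)-1-[2-fluoro-4,6-bis(methoxymethoxy)-3,5-bis(3-methylbut-2-en-1-yl)phenyl]-3-[4-methoxy-3-(methoxymethoxy)-5-(3-methylbut-2-en-1-yl)phenyl]-3-(triethylsilyloxy)propan-1-one | O=C(C[C@@H](c1cc(OCOC)c(OC)c(CC=C(C)C)c1)O[Si](CC)(CC)CC)c1c(F)c(CC=C(C)C)c(OCOC)c(CC=C(C)C)c1OCOC
F7 | step 2 | [2-fluoro-4,6-bis(methoxymethoxy)-1,3-phenylene]bis(trimethylsilane) | COCOc1cc(OCOC)c([Si](C)(C)C)c(F)c1[Si](C)(C)C
F8 | step 2 | [2-fluoro-4,6-bis(methoxymethoxy)-5-(3-methylbut-2-en-1-yl)-1,3-phenylene]bis(trimethylsilane) | COCOc1c(CC=C(C)C)c(OCOC)c([Si](C)(C)C)c(F)c1[Si](C)(C)C
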